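**Retrosynthetic overview**

Germacrane numbering is used throughout: C1=C10 alkene with C14 on C10, C4–C5 epoxide with C15 on C4, lactone oxygen on C6, C11–C13 on C7, esters on C8 and C9.
The ten-membered carbocycle is opened at C3–C4. C3 is a plain methylene beside the trisubstituted C4 of the C4–C5 epoxide, so this bond is made by a B-alkyl Suzuki macrocyclization of a C2=C3 diene terminus onto an (E)-C4 vinyl iodide, whose geometry becomes that of the 4,5-alkene and then of the trans-epoxide.
The seco compound is split at C9–C10 into a (Z)-2-iodopentadienyl silyl ether (from acrolein by an iodo-Wittig olefination that fixes C2 cis to C9) and a lactone aldehyde; Felkin–Anh addition sets C9.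
The lactone aldehyde comes from an Evans syn-aldol of a succinate imide (C7, C8), asymmetric transfer hydrogenation of an ynone (C6), lactonization and hydrozirconation–iodination.
Ring order: γ-lactone first, ten-membered ring second, epoxide last; the C13 methylene, the C14 ester and the two acyl groups are set after ring closure.

Key step: step 15

Remark: 2-[(4-methoxybenzyl)oxy]acetaldehyde and mono-tert-butyl succinate are taken as purchasable.

**Route**

Step 1
Reactants: 1 acrolein; 2 methyl (triphenylphosphoranylidene)acetate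
Product: 4 methyl (2Z)-2-iodopenta-2,4-dienoate, via iodo ylide 3 (not isolated)
Conditions: NIS, MeCN, −20 °C; then 1, −20 °C to rt
Reagents that add atoms: N-iodosuccinimide, O=C1CCC(=O)N1I
Why: Wittig olefination of acrolein with the α-iodo ester ylide made in the flask by iodination of 2 (the succinimide anion re-forms the ylide); as with other ester-stabilized ylides the ester should end up trans to the vinyl group, which places iodine cis to it (2Z).

Step 2
Reactants: 4 methyl (2Z)-2-iodopenta-2,4-dienoate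
Product: 5 (2Z)-2-iodopenta-2,4-dien-1-ol
Conditions: i-Bu2AlH, CH2Cl2, −78 °C
Reagents that add atoms: none
Why: 1,2-Reduction of the dienoate by the aluminium hydride at low temperature should give the allylic alcohol without touching the C–I bond or the alkene geometry.

Step 3
Reactants: 5 (2Z)-2-iodopenta-2,4-dien-1-ol
Product: 6 tert-butyl{[(2Z)-2-iodopenta-2,4-dien-1-yl]oxy}dimethylsilane
Conditions: TBSCl, imidazole, CH2Cl2, 0 °C to rt
Reagents that add atoms: tert-butyldimethylsilyl chloride, CC(C)(C)[Si](C)(C)Cl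
Why: Imidazole-promoted silylation of the primary alcohol protects O14 for the organolithium, borane and enolate steps.

Step 4
Reactants: 7 (4R)-4-benzyl-1,3-oxazolidin-2-one; 8 mono-tert-butyl succinate
Product: 10 tert-butyl 4-[(4R)-4-benzyl-2-oxo-1,3-oxazolidin-3-yl]-4-oxobutanoate, via mixed anhydride 9 (not isolated)
Conditions: t-BuCOCl, Et3N, THF, −20 °C; then 7, LiCl, −20 °C to rt
Reagents that add atoms: none
Why: N-Acylation of the oxazolidinone through the mixed pivalic anhydride (LiCl/Et3N protocol); attack should occur at the unhindered succinyl carbonyl.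

Step 5
Reactants: 10 succinate imide; 11 2-[(4-methoxybenzyl)oxy]acetaldehyde
Product: 13 syn-aldol imide (7R,8R), via boron enolate 12 (not isolated)
Conditions: Bu2BOTf, i-Pr2NEt, CH2Cl2, 0 °C; then 11, −78 to 0 °C; pH 7 buffer, MeOH, H2O2
Reagents that add atoms: none
Why: Evans syn-aldol reaction: the chelated (Z)-boron enolate, formed at the imide α-carbon only, adds through a chair transition state on the face away from the benzyl group, which should set C7 (R) and C8 (R) syn.

Step 6
Reactants: 13 syn-aldol imide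
Product: 14 Weinreb amide (7R,8R) with free C8 hydroxyl
Conditions: MeNHOMe·HCl, AlMe3, CH2Cl2, −10 to 0 °C
Reagents that add atoms: N,O-dimethylhydroxylamine hydrochloride, CNOC.Cl
Why: Weinreb transamination of the aldol imide by the aluminium amide, assisted by the free β-hydroxyl; the tert-butyl ester should be too hindered to react and the auxiliary is released.

Step 7
Reactants: 14 Weinreb amide
Product: 15 C8 TBS ether of the Weinreb amide
Conditions: TBSOTf, 2,6-lutidine, CH2Cl2, −78 °C
Reagents that add atoms: tert-butyldimethylsilyl triflate, CC(C)(C)[Si](C)(C)OS(=O)(=O)C(F)(F)F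
Why: Silylation of the secondary alcohol with the silyl triflate at low temperature blocks O8 before O6 exists, so that only O6 can later close the lactone, and provides the non-chelating α-silyloxy group needed in step 13.

Step 8
Reactants: 15 silylated Weinreb amide; 16 1-propynylmagnesium bromide
Product: 17 ynone (7R,8R)
Conditions: THF, −20 to 0 °C; NH4Cl (aq) at −20 °C
Reagents that add atoms: none
Why: Weinreb ketone synthesis: the magnesium-chelated tetrahedral adduct should stop at the ynone stage, and the tert-butyl ester is inert at this temperature.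

Step 9
Reactants: 17 ynone
Product: 19 alkynyl lactone (6S,7S,8R), via propargylic alcohol 18 (not isolated)
Conditions: Ru[(S,S)-TsDPEN](p-cymene) (cat.), i-PrOH, rt; then solvent exchange, TsOH·H2O (cat.), CH2Cl2, rt
Reagents that add atoms: none
Why: Noyori asymmetric transfer hydrogenation of an α,β-acetylenic ketone, in which the (S,S) catalyst should give the 6S alcohol under catalyst control (the alkynyl group takes the place of the aryl group of the usual model), followed by acid-catalysed lactonization of the γ-hydroxy tert-butyl ester through O6, the only free hydroxyl.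

Step 10
Reactants: 19 alkynyl lactone
Product: 21 (E)-vinyl iodide lactone (6S,7S,8R), via vinylzirconocene 20 (not isolated)
Conditions: Cp2Zr(H)Cl (2.2 equiv), THF, rt to 40 °C; then I2, 0 °C
Reagents that add atoms: iodine, II
Why: Syn hydrozirconation of the internal alkyne, which under equilibration with excess Cp2Zr(H)Cl should place zirconium on the less hindered methyl-bearing C4, then iodinolysis with retention, giving iodine trans to C6.

Step 11
Reactants: 21 vinyl iodide lactone
Product: 22 primary alcohol at C9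
Conditions: DDQ, CH2Cl2–pH 7 buffer, 0 °C to rt
Reagents that add atoms: none
Why: Oxidative cleavage of the 4-methoxybenzyl ether by DDQ through the benzylic oxocarbenium ion and its hydrolysis; silyl ether, lactone and vinyl iodide should be inert.

Step 12
Reactants: 22 primary alcohol
Product: 23 α-silyloxy aldehyde (C9 aldehyde)
Conditions: Dess–Martin periodinane, CH2Cl2, 0 °C to rt
Reagents that add atoms: none
Why: Dess–Martin oxidation of the primary alcohol under near-neutral conditions should give the aldehyde without epimerization at C8.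

Step 13
Reactants: 6 dienyl iodide; 23 α-silyloxy aldehyde
Product: 25 dienyl carbinol (6S,7S,8R,9S), via dienyllithium 24 (not isolated)
Conditions: 6, t-BuLi (2.0 equiv per 6), Et2O, −78 °C; then 23, −78 °C; NH4Cl (aq) at −78 °C
Reagents that add atoms: none
Why: Iodine–lithium exchange with retention of alkene geometry and 1,2-addition of the alkenyllithium to the aldehyde, which reacts faster than the lactone at −78 °C; polar Felkin–Anh attack anti to the C8 silyloxy group should give the 8,9-anti (9S) alcohol.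

Step 14
Reactants: 25 dienyl carbinol
Product: 26 diene lactone with the C4 vinyl iodide (C8 OTBS, C9 OTES, C14 OTBS)
Conditions: Et3SiOTf, 2,6-lutidine, CH2Cl2, −78 °C
Reagents that add atoms: triethylsilyl triflate, CC[Si](CC)(CC)OS(=O)(=O)C(F)(F)F
Why: Silylation of the hindered allylic alcohol with the silyl triflate under non-acidic conditions blocks O9 against silyl migration from O8 in the basic steps that follow.

Step 15
Reactants: 26 diene lactone with the C4 vinyl iodide
Product: 28 ten-membered 1(10),4-dienolide (6R,7S,8R,9S), via B-alkyl-9-BBN borane 27 (not isolated)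
Conditions: 9-BBN, THF, 0 °C to rt; then slow addition to Pd(dppf)Cl2 (20 mol%), AsPh3, Cs2CO3, DMF–THF–H2O, about 1 mM, rt to 50 °C
Reagents that add atoms: none
Why: 9-BBN adds to the unhindered terminal C2=C3 bond of the diene with boron on C3; zerovalent palladium then inserts into the C4–I bond, base converts the borane into a borate that transfers C3 to palladium, and reductive elimination forms C3–C4. The closest known reaction type is the B-alkyl Suzuki–Miyaura macrocyclization of a hydroborated terminal alkene onto a vinyl iodide. The ten-membered carbocycle closes head to tail by C(sp3)–C(sp2) reductive elimination from an eleven-membered palladacycle, helped by the trans-lactone and the C1=C10 alkene (C2 cis to C9), which hold C3 near C4. No stereocenter is formed; the C4=C5 geometry is that of the iodide, since oxidative addition and reductive elimination both go with retention. The step needs site-selective hydroboration, secured by the low reactivity of 9-BBN toward trisubstituted alkenes and vinyl iodides, and ring closure in preference to oligomerization and β-hydride loss, secured by high dilution and the wide bite angle of dppf.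

Step 16
Reactants: 28 ten-membered dienolide
Product: 29 C11 dimethylaminomethyl lactone (C11 epimers)
Conditions: LiN(i-Pr)2, THF, −78 °C; then CH2=NMe2+ I− (Eschenmoser's salt), −78 °C to rt
Reagents that add atoms: N,N-dimethylmethyleneiminium iodide, C=[N+](C)C.[I-]
Why: Mannich reaction of the lactone lithium enolate (C11 is the only acidic position) with the preformed iminium salt; the C11 configuration is of no consequence.

Step 17
Reactants: 29 Mannich base
Product: 31 α-methylene lactone, via ammonium iodide 30 (not isolated)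
Conditions: MeI, MeOH, rt; then NaHCO3, CH2Cl2–H2O, rt
Reagents that add atoms: none
Why: Exhaustive N-methylation and E1cB (Hofmann-type) loss of trimethylamine should unveil the C11=C13 exocyclic alkene.

Step 18
Reactants: 31 α-methylene lactone
Product: 32 C9,C14 diol (C8 OTBS kept)
Conditions: HF·pyridine, pyridine, THF, 0 °C
Reagents that add atoms: none
Why: Fluoride-mediated desilylation, selective for the primary allylic TBS ether and the more labile triethylsilyl ether; the hindered secondary TBS ether on C8 should survive the buffered reagent at 0 °C.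

Step 19
Reactants: 32 diol
Product: 33 C14 enal with free C9 hydroxyl
Conditions: TEMPO (cat.), PhI(OAc)2, CH2Cl2, rt
Reagents that add atoms: none
Why: Oxoammonium (TEMPO) oxidation, selective for the primary allylic alcohol over the hindered secondary C9 hydroxyl; O8 stays silylated so that no hemiacetal with C14 can form.

Step 20
Reactants: 33 enal
Product: 34 C14 carboxylic acid
Conditions: NaClO2, NaH2PO4, 2-methylbut-2-ene, t-BuOH–H2O, 0 °C to rt
Reagents that add atoms: sodium chlorite, [Na+].[O-]Cl=O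
Why: Pinnick oxidation of the enal to the acid, with 2-methylbut-2-ene trapping HOCl so that the C4=C5 alkene is spared.

Step 21
Reactants: 34 carboxylic acid
Product: 35 C14 methyl ester with free C9 hydroxyl
Conditions: MeI, KHCO3, DMF, rt
Reagents that add atoms: iodomethane, CI
Why: O-Alkylation of the carboxylate (SN2 on iodomethane) under weakly basic conditions avoids diazoalkanes, which could add to the α-methylene lactone.

Step 22
Reactants: 35 hydroxy ester
Product: 36 C9 acetate
Conditions: Ac2O, pyridine, DMAP (cat.), CH2Cl2, 0 °C to rt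
Reagents that add atoms: acetic anhydride, CC(=O)OC(C)=O
Why: DMAP-catalysed acylation of the secondary allylic alcohol installs the C9 acetate.

Step 23
Reactants: 36 C9 acetate
Product: 37 C8 alcohol
Conditions: HF·pyridine, THF, 0 °C to rt
Reagents that add atoms: none
Why: Acidic fluoride cleavage of the remaining silyl ether; the non-basic medium should suppress acetyl migration from O9 to O8 and translactonization.

Step 24
Reactants: 37 C8 alcohol
Product: 38 8-methacrylate 9-acetate 1(10),4,11(13)-trienolide methyl ester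
Conditions: methacrylic anhydride, Et3N, DMAP (cat.), CH2Cl2, 0 °C to rt
Reagents that add atoms: methacrylic anhydride, C=C(C)C(=O)OC(=O)C(C)=C
Why: DMAP-catalysed acylation with the anhydride esterifies the C8 hydroxyl.

Step 25
Reactants: 38 trienolide
Product: 39 target CNP0153978.4
Conditions: mCPBA, CH2Cl2, 0 °C
Reagents that add atoms: 3-chloroperoxybenzoic acid, OOC(=O)c1cccc(Cl)c1
Why: Prilezhaev epoxidation: the peracid should react only with the electron-rich trisubstituted C4=C5 alkene (the other three alkenes are conjugated to carbonyl groups) and from its outer face, the inner face being blocked by the ring in the conformation fixed by the trans-lactone, as in related germacranolide 4,5-alkenes, which should give the trans 4R,5R-epoxide.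

**Compound list**

1 | acrolein | C=CC=O | starting material
2 | methyl (triphenylphosphoranylidene)acetate | COC(=O)C=P(c1ccccc1)(c1ccccc1)c1ccccc1 | starting material
3 | methyl iodo(triphenylphosphoranylidene)acetate | COC(=O)C(I)=P(c1ccccc1)(c1ccccc1)c1ccccc1 | intermediate
4 | methyl (2Z)-2-iodopenta-2,4-dienoate | C=C/C=C(\I)C(=O)OC | intermediate
5 | (2Z)-2-iodopenta-2,4-dien-1-ol | C=C/C=C(\I)CO | intermediate
6 | tert-butyl{[(2Z)-2-iodopenta-2,4-dien-1-yl]oxy}dimethylsilane | C=C/C=C(\I)CO[Si](C)(C)C(C)(C)C | intermediate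
7 | (4R)-4-benzyl-1,3-oxazolidin-2-one | O=C1N[C@H](Cc2ccccc2)CO1 | starting material
8 | 4-tert-butoxy-4-oxobutanoic acid (mono-tert-butyl succinate) | CC(C)(C)OC(=O)CCC(=O)O | starting material
9 | mixed anhydride of 8 with pivalic acid | CC(C)(C)OC(=O)CCC(=O)OC(=O)C(C)(C)C | intermediate
10 | tert-butyl 4-[(4R)-4-benzyl-2-oxo-1,3-oxazolidin-3-yl]-4-oxobutanoate | CC(C)(C)OC(=O)CCC(=O)N1C(=O)OC[C@H]1Cc1ccccc1 | intermediate
11 | 2-[(4-methoxybenzyl)oxy]acetaldehyde | COc1ccc(COCC=O)cc1 | starting material
12 | (Z)-dibutylboron enolate of 10 | CCCCB(CCCC)O/C(=C\CC(=O)OC(C)(C)C)N1C(=O)OC[C@H]1Cc1ccccc1 | intermediate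
13 | tert-butyl (3R,4R)-3-{[(4R)-4-benzyl-2-oxo-1,3-oxazolidin-3-yl]carbonyl}-4-hydroxy-5-[(4-methoxybenzyl)oxy]pentanoate | COc1ccc(COC[C@H](O)[C@@H](CC(=O)OC(C)(C)C)C(=O)N2C(=O)OC[C@H]2Cc2ccccc2)cc1 | intermediate
14 | tert-butyl (3R,4R)-4-hydroxy-3-[methoxy(methyl)carbamoyl]-5-[(4-methoxybenzyl)oxy]pentanoate | COc1ccc(COC[C@H](O)[C@@H](CC(=O)OC(C)(C)C)C(=O)N(C)OC)cc1 | intermediate
15 | tert-butyl (3R,4R)-4-[(tert-butyldimethylsilyl)oxy]-3-[methoxy(methyl)carbamoyl]-5-[(4-methoxybenzyl)oxy]pentanoate | COc1ccc(COC[C@H](O[Si](C)(C)C(C)(C)C)[C@@H](CC(=O)OC(C)(C)C)C(=O)N(C)OC)cc1 | intermediate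
16 | 1-propynylmagnesium bromide | CC#C[Mg]Br | starting material
17 | tert-butyl (3R)-3-{(1R)-1-[(tert-butyldimethylsilyl)oxy]-2-[(4-methoxybenzyl)oxy]ethyl}-4-oxohept-5-ynoate | COc1ccc(COC[C@H](O[Si](C)(C)C(C)(C)C)[C@@H](CC(=O)OC(C)(C)C)C(=O)C#CC)cc1 | intermediate
18 | tert-butyl (3S,4S)-3-{(1R)-1-[(tert-butyldimethylsilyl)oxy]-2-[(4-methoxybenzyl)oxy]ethyl}-4-hydroxyhept-5-ynoate | COc1ccc(COC[C@H](O[Si](C)(C)C(C)(C)C)[C@@H](CC(=O)OC(C)(C)C)[C@H](O)C#CC)cc1 | intermediate
19 | (4S,5S)-4-{(1R)-1-[(tert-butyldimethylsilyl)oxy]-2-[(4-methoxybenzyl)oxy]ethyl}-5-(prop-1-yn-1-yl)oxolan-2-one | COc1ccc(COC[C@H](O[Si](C)(C)C(C)(C)C)[C@H]2CC(=O)O[C@@H]2C#CC)cc1 | intermediate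
20 | C4 chlorozirconocene of 19 (zirconium trans to C6) | COc1ccc(COC[C@H](O[Si](C)(C)C(C)(C)C)[C@H]2CC(=O)O[C@@H]2/C=C(\C)[Zr](Cl)(C3C=CC=C3)C3C=CC=C3)cc1 | intermediate
21 | (4S,5S)-4-{(1R)-1-[(tert-butyldimethylsilyl)oxy]-2-[(4-methoxybenzyl)oxy]ethyl}-5-[(1E)-2-iodoprop-1-en-1-yl]oxolan-2-one | COc1ccc(COC[C@H](O[Si](C)(C)C(C)(C)C)[C@H]2CC(=O)O[C@@H]2/C=C(\C)I)cc1 | intermediate
22 | (4S,5S)-4-{(1R)-1-[(tert-butyldimethylsilyl)oxy]-2-hydroxyethyl}-5-[(1E)-2-iodoprop-1-en-1-yl]oxolan-2-one | OC[C@H](O[Si](C)(C)C(C)(C)C)[C@H]1CC(=O)O[C@@H]1/C=C(\C)I | intermediate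
23 | (2R)-2-[(tert-butyldimethylsilyl)oxy]-2-{(2S,3S)-2-[(1E)-2-iodoprop-1-en-1-yl]-5-oxooxolan-3-yl}acetaldehyde | O=C[C@H](O[Si](C)(C)C(C)(C)C)[C@H]1CC(=O)O[C@@H]1/C=C(\C)I | intermediate
24 | (Z)-2-lithio analogue of 6 (lithium cis to the vinyl group) | C=C/C=C(\[Li])CO[Si](C)(C)C(C)(C)C | intermediate
25 | (4S,5S)-4-[(1R,2S,3Z)-1-[(tert-butyldimethylsilyl)oxy]-3-{[(tert-butyldimethylsilyl)oxy]methyl}-2-hydroxyhexa-3,5-dien-1-yl]-5-[(1E)-2-iodoprop-1-en-1-yl]oxolan-2-one | C=C/C=C(/CO[Si](C)(C)C(C)(C)C)[C@H](O)[C@H](O[Si](C)(C)C(C)(C)C)[C@H]1CC(=O)O[C@@H]1/C=C(\C)I | intermediate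
26 | triethylsilyl ether of 25 at O9 (6S,7S,8R,9S), the key-step precursor | C=C/C=C(/CO[Si](C)(C)C(C)(C)C)[C@H](O[Si](CC)(CC)CC)[C@H](O[Si](C)(C)C(C)(C)C)[C@H]1CC(=O)O[C@@H]1/C=C(\C)I | intermediate
27 | C3 9-borabicyclo[3.3.1]nonan-9-yl adduct of 26 | C1CC2CCCC(C1)B2CC/C=C(/CO[Si](C)(C)C(C)(C)C)[C@H](O[Si](CC)(CC)CC)[C@H](O[Si](C)(C)C(C)(C)C)[C@H]1CC(=O)O[C@@H]1/C=C(\C)I | intermediate
28 | (1(10)Z,4E,6R,7S,8R,9S)-8,14-bis[(tert-butyldimethylsilyl)oxy]-9-[(triethylsilyl)oxy]germacra-1(10),4-dien-12,6-olide | CC(C)(C)[Si](C)(C)O[C@@H]1[C@H]2CC(=O)O[C@@H]2/C=C(\C)CC/C=C(/CO[Si](C)(C)C(C)(C)C)[C@@H]1O[Si](CC)(CC)CC | intermediate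
29 | 13-(dimethylamino) derivative of 28 (C11 epimers) | CC(C)(C)[Si](C)(C)O[C@@H]1[C@H]2C(CN(C)C)C(=O)O[C@@H]2/C=C(\C)CC/C=C(/CO[Si](C)(C)C(C)(C)C)[C@@H]1O[Si](CC)(CC)CC | intermediate
30 | 13-(trimethylammonio) derivative of 28, iodide | CC(C)(C)[Si](C)(C)O[C@@H]1[C@H]2C(C[N+](C)(C)C)C(=O)O[C@@H]2/C=C(\C)CC/C=C(/CO[Si](C)(C)C(C)(C)C)[C@@H]1O[Si](CC)(CC)CC.[I-] | intermediate
31 | (1(10)Z,4E,6R,7S,8R,9S)-8,14-bis[(tert-butyldimethylsilyl)oxy]-9-[(triethylsilyl)oxy]germacra-1(10),4,11(13)-trien-12,6-olide | CC(C)(C)[Si](C)(C)O[C@@H]1[C@H]2C(=C)C(=O)O[C@@H]2/C=C(\C)CC/C=C(/CO[Si](C)(C)C(C)(C)C)[C@@H]1O[Si](CC)(CC)CC | intermediate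
32 | (6R,7S,8R,9S)-8-[(tert-butyldimethylsilyl)oxy]-9,14-dihydroxygermacra-1(10),4,11(13)-trien-12,6-olide (C2 cis to C9, 4E) | CC(C)(C)[Si](C)(C)O[C@@H]1[C@H]2C(=C)C(=O)O[C@@H]2/C=C(\C)CC/C=C(/CO)[C@@H]1O | intermediate
33 | (6R,7S,8R,9S)-8-[(tert-butyldimethylsilyl)oxy]-9-hydroxy-14-oxogermacra-1(10),4,11(13)-trien-12,6-olide (C2 cis to C9, 4E) | CC(C)(C)[Si](C)(C)O[C@@H]1[C@H]2C(=C)C(=O)O[C@@H]2/C=C(\C)CC/C=C(/C=O)[C@@H]1O | intermediate
34 | (6R,7S,8R,9S)-8-[(tert-butyldimethylsilyl)oxy]-9-hydroxy-12-oxo-12,6-epoxygermacra-1(10),4,11(13)-trien-14-oic acid (C2 cis to C9, 4E) | CC(C)(C)[Si](C)(C)O[C@@H]1[C@H]2C(=C)C(=O)O[C@@H]2/C=C(\C)CC/C=C(/C(=O)O)[C@@H]1O | intermediate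
35 | methyl ester of 34 | CC(C)(C)[Si](C)(C)O[C@@H]1[C@H]2C(=C)C(=O)O[C@@H]2/C=C(\C)CC/C=C(/C(=O)OC)[C@@H]1O | intermediate
36 | 9-O-acetyl derivative of 35 | CC(C)(C)[Si](C)(C)O[C@@H]1[C@H]2C(=C)C(=O)O[C@@H]2/C=C(\C)CC/C=C(/C(=O)OC)[C@@H]1OC(C)=O | intermediate
37 | methyl (6R,7R,8R,9S)-9-acetoxy-8-hydroxy-12-oxo-12,6-epoxygermacra-1(10),4,11(13)-trien-14-oate (C2 cis to C9, 4E) | O[C@@H]1[C@H]2C(=C)C(=O)O[C@@H]2/C=C(\C)CC/C=C(/C(=O)OC)[C@@H]1OC(C)=O | intermediate
38 | methyl (6R,7S,8R,9S)-9-acetoxy-8-(methacryloyloxy)-12-oxo-12,6-epoxygermacra-1(10),4,11(13)-trien-14-oate (C2 cis to C9, 4E) | C=C(C)C(=O)O[C@@H]1[C@H]2C(=C)C(=O)O[C@@H]2/C=C(\C)CC/C=C(/C(=O)OC)[C@@H]1OC(C)=O | intermediate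
39 | CNP0153978.4, the (4R,5R,6S,7R,8R,9S)-4,5-epoxide of 38 | C=C(C)C(=O)O[C@@H]1[C@H]2C(=C)C(=O)O[C@@H]2[C@H]2O[C@]2(C)CC/C=C(/C(=O)OC)[C@@H]1OC(C)=O | target

**Totals**

Total step count: 25.
Longest linear sequence: 22 steps (steps 4 to 25, from 7 and 8). Steps 1 to 3 give fragment 6, which joins at step 13.

**Steps most likely to fail**

1. Step 15 (key step). Transmetalation from the borate may be too slow for the strained ring-forming event, so that oligomerization, protodeboronation or β-hydride elimination take over. The fallback sets out from 26 and comes back at 28. Hydroboration with 9-BBN as in step 15 gives 27, which is oxidized (NaBO3·4H2O, THF–H2O) to the primary alcohol F1. Appel iodination (PPh3, I2, imidazole, CH2Cl2) should give the primary iodide F2. Zinc insertion (Zn dust, LiCl, THF, 25 °C), which is much faster for the alkyl than for the vinyl iodide, gives the alkylzinc iodide F3. Intramolecular Negishi coupling (Pd[P(t-Bu)3]2, THF–NMP, high dilution) should then close the same C3–C4 bond and give 28.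

2. Step 13. Facial selectivity at C9 may be poor, and the basic alkenyllithium may enolize the α-silyloxy aldehyde or attack the lactone or the C4–I bond. The fallback sets out from 25 as obtained, whatever its epimer ratio at C9, and comes back at 25. Dess–Martin oxidation gives the dienone F4, and the C9 carbinol is then set by reagent-controlled Corey–Bakshi–Shibata reduction (catecholborane, toluene, −78 °C). The (S)-methyl oxazaborolidine is the enantiomer to use if the α-branched dienyl group acts as the larger substituent; this assignment is not certain and would be checked first.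

3. Step 10. Regiocontrol in the hydrozirconation may be incomplete; zirconium on C5 would be lost by β-elimination of the lactone oxygen to an allene, and the excess hydride may slowly reduce the lactone. The fallback sets out from 19 and comes back at 21. Platinum-catalysed syn hydrosilylation (PtCl2, XPhos, Et3SiH, THF, 50 °C), which places silicon on the alkyne carbon remote from the oxygen-bearing C6, should give the vinylsilane F5. Iododesilylation with retention (NIS, MeCN–ClCH2CN, 0 °C) should then give 21.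

**Further compounds**

F1 | step 15 | C3 primary alcohol from hydroboration–oxidation of 26 | OCC/C=C(/CO[Si](C)(C)C(C)(C)C)[C@H](O[Si](CC)(CC)CC)[C@H](O[Si](C)(C)C(C)(C)C)[C@H]1CC(=O)O[C@@H]1/C=C(\C)I
F2 | step 15 | C3 primary iodide | ICC/C=C(/CO[Si](C)(C)C(C)(C)C)[C@H](O[Si](CC)(CC)CC)[C@H](O[Si](C)(C)C(C)(C)C)[C@H]1CC(=O)O[C@@H]1/C=C(\C)I
F3 | step 15 | C3 alkylzinc iodide | I[Zn]CC/C=C(/CO[Si](C)(C)C(C)(C)C)[C@H](O[Si](CC)(CC)CC)[C@H](O[Si](C)(C)C(C)(C)C)[C@H]1CC(=O)O[C@@H]1/C=C(\C)I
F4 | step 13 | C9 dienone from oxidation of 25 | C=C/C=C(/CO[Si](C)(C)C(C)(C)C)C(=O)[C@H](O[Si](C)(C)C(C)(C)C)[C@H]1CC(=O)O[C@@H]1/C=C(\C)I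
F5 | step 10 | C4 triethylsilyl alkene from hydrosilylation of 19 (silicon trans to C6) | COc1ccc(COC[C@H](O[Si](C)(C)C(C)(C)C)[C@H]2CC(=O)O[C@@H]2/C=C(\C)[Si](CC)(CC)CC)cc1
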